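The cyclohexene is disconnected at C4–C12' and C5–C15' by a biomimetic Diels–Alder reaction into trans-communic acid and a trans-cyclononene carboxylic acid. The plan rests on how that nine-membered ring (C1–C9, caryophyllane numbering) arises. The 1,5-relation between C8 and the C4=C5 double bond is a Grob retron. The precursor is a 4-7-4 tricycle, a bicyclo[5.2.0]nonan-1-ol whose C5–C8 bond divides the future ring into a cycloheptane and a cyclobutane. It is epoxidised at its C4 exocyclic methylene and fragments. One operation enlarges seven ring atoms to nine, releases cyclobutane and epoxide strain, unveils the C8 ketone and the oxygenated C12, and fixes the trans double bond stereospecifically.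

Key step: step 10

Atom labels: caryophyllane numbers for the sesquiterpene half (nine-membered ring C1–C9; cyclobutane C1, C9, C10, C11; C12 on C4; C13 on C8). Primed labdane numbers for the diterpene half (diene C12'=C13'–C14'=C15').
Assumption: the sense of induction in step 1 is taken from the behaviour of cyclohex-2-enone. The antipode of the ligand is used if the opposite enantiomer of 3 results.

Step 1
Reactants: 1 cyclopent-2-en-1-one; 2 isobutene
Product: 3 (1R,5R)-6,6-dimethylbicyclo[3.2.0]heptan-2-one (cis-fused; ketone = C8; fusion carbons = C9 and C1)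
Conditions: hν (366 nm), oxazaborolidine from (R)-α,α-bis(3,5-dimethylphenyl)prolinol and 2,4,6-trifluorophenylboronic acid activated with AlBr3 (50 mol %), CH2Cl2, −75 °C
Reagents that add atoms: none
Why: Enantioselective enone–alkene [2+2] photocycloaddition in which the Lewis-acid-bound enone is excited selectively and shielded on one face by the ligand aryl groups, isobutene adds head-to-tail (CMe2 to the β-carbon), and the bicyclo[3.2.0] skeleton enforces the cis fusion, so that C1 is set for good and C9 provisionally (corrected in step 11).

Step 2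
Reactants: 3 (1R,5R)-6,6-dimethylbicyclo[3.2.0]heptan-2-one
Product: 4 (1R,5R)-6,6-dimethyl-2-(trimethylsilyloxy)bicyclo[3.2.0]hept-2-ene
Conditions: LiN(iPr)2, THF, −78 °C; Me3SiCl
Reagents that add atoms: chlorotrimethylsilane C[Si](C)(C)Cl
Why: Kinetic deprotonation at the only unhindered α-methylene (C3) followed by O-silylation (silyl enol ether formation) leaves both stereocentres untouched.

Step 3
Reactants: 4 (1R,5R)-6,6-dimethyl-2-(trimethylsilyloxy)bicyclo[3.2.0]hept-2-ene
Product: 5 4-5-4 tricyclic dichlorocyclobutanone (CCl2 = C5 on the siloxy carbon C8; C=O = C4 on C3; new ring on the face opposite to C10/C11)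
Conditions: Cl3CCOCl, Zn/Cu couple, Et2O, 25 °C
Reagents that add atoms: trichloroacetyl chloride ClC(Cl)(Cl)C(=O)Cl
Why: Thermal ketene–enol ether [2+2] cycloaddition in which the ketene carbonyl carbon bonds to the nucleophilic C3 on the convex face, and the two new stereocentres are erased again in step 4.

Step 4
Reactants: 5 4-5-4 tricyclic dichlorocyclobutanone
Product: 7 (1R,7R)-8,8-dimethylbicyclo[5.2.0]nonane-2,4-dione (C8 and C4 carbonyls; C5 methylene between them), via dechlorinated cyclobutanone 6 (not isolated)
Conditions: Zn, AcOH, i-PrOH/H2O, 80 °C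
Reagents that add atoms: none
Why: Zinc reduces both C–Cl bonds and loss of the silyl group triggers a retro-aldol cleavage of the C8–C3 bond of the donor–acceptor cyclobutane, a known two-carbon ring expansion of silyloxy cyclobutanones that turns the five-membered ring into the seven-membered 1,3-dione.

Step 5
Reactants: 7 (1R,7R)-8,8-dimethylbicyclo[5.2.0]nonane-2,4-dione
Product: 8 (1R,7R)-4-methoxy-8,8-dimethylbicyclo[5.2.0]non-3-en-2-one (OMe on C4; ketone C8)
Conditions: MeOH, p-TsOH (5 mol %), 4 Å molecular sieves, 65 °C
Reagents that add atoms: methanol CO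
Why: Acid-catalysed vinylogous ester formation under equilibrating conditions should place the methoxy group on the less hindered carbonyl carbon C4, which is flanked by a methylene, and leave the carbonyl next to the ring-fusion carbon C9.

Step 6
Reactants: 8 (1R,7R)-4-methoxy-8,8-dimethylbicyclo[5.2.0]non-3-en-2-one
Product: 9 (1R,7R)-2-(tert-butyldimethylsilyloxy)-8,8-dimethylbicyclo[5.2.0]non-2-en-4-one (OSi on C8; ketone C4)
Conditions: t-BuMe2SiCl (1.0 equiv), NaI (1.0 equiv), MeCN, 0 to 25 °C
Reagents that add atoms: tert-butyldimethylsilyl chloride CC(C)(C)[Si](C)(C)Cl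
Why: Silyl iodide dealkylation in which silicon binds the carbonyl oxygen on C8 and iodide removes the methyl group by SN2 attack, so the two oxygen functions exchange roles regiospecifically and the fixed s-trans geometry of the ring prevents intramolecular silyl return.

Step 7
Reactants: 9 (1R,7R)-2-(tert-butyldimethylsilyloxy)-8,8-dimethylbicyclo[5.2.0]non-2-en-4-one; 10 ethylene
Product: 11 4-7-4 tricyclic ketone (new cyclobutane C5–C6–C7–C8 cis-fused; OSi on C8; ketone C4; C6–C7 bridge on the face opposite to C10/C11)
Conditions: hν (medium-pressure Hg lamp, Pyrex), C2H4 (saturated), CH2Cl2, −78 °C; then basic Al2O3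
Reagents that add atoms: none
Why: Enone–alkene [2+2] photocycloaddition (the first half of a De Mayo reaction, whose retro-aldol step is blocked by the silyl group), with contact with base settling the enolisable C5 in the cis-fused form, and with the face attacked being irrelevant because C5 and C8 become trigonal in step 10.

Step 8
Reactants: 11 4-7-4 tricyclic ketone
Product: 12 4-7-4 tricyclic silyl ether with C4=C12 exocyclic methylene
Conditions: Ph3PCH3Br, KOtBu, THF, 0 to 25 °C
Reagents that add atoms: methyltriphenylphosphonium bromide C[P+](c1ccccc1)(c1ccccc1)c1ccccc1.[Br-]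
Why: Wittig methylenation of the only carbonyl group brings in C12, and the protected tertiary oxygen cannot start a retro-aldol reaction.

Step 9
Reactants: 12 4-7-4 tricyclic silyl ether with C4=C12 exocyclic methylene
Product: 13 4-7-4 tricyclic homoallylic cyclobutanol (free C8–OH; C4=C12)
Conditions: Bu4NF, AcOH, THF, 25 °C
Reagents that add atoms: none
Why: Fluoride desilylation buffered with acetic acid frees the tertiary alcohol without building up the alkoxide that could expel an allyl anion.

Step 10
Reactants: 13 4-7-4 tricyclic homoallylic cyclobutanol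
Product: 15 (1R,9R)-12-hydroxy-13-norcaryophyll-4-en-8-one (nine-membered ring; trans ring double bond with C12 cis to C6; cis-fused cyclobutane), via epoxy alcohol 14 (not isolated)
Conditions: t-BuOOH, Ti(OiPr)4 (20 mol %), CH2Cl2, 0 °C, then 40 °C
Reagents that add atoms: tert-butyl hydroperoxide CC(C)(C)OO
Why: The titanium alkoxide of the tertiary C8 hydroxyl delivers oxygen to the face of the C4=C12 double bond that it occupies (hydroxyl-directed epoxidation of a homoallylic alcohol), giving 14 with the C4–O bond trans to C6. In 14 the C5–C8 bond can stand antiperiplanar to that C4–O bond, so the oxygen at C8 pushes, the Lewis-acid-bound oxirane pulls, and C5–C8 breaks in a concerted Grob-type epoxy alcohol fragmentation, the closest known reaction type, driven here by the loss of cyclobutane and epoxide strain. The only ring closed is the transient oxirane (syn oxygen transfer); the nine-membered ring is not closed but uncovered when the bond shared by the seven- and four-membered rings is cut, which is a two-atom ring expansion. The transient stereocentre C4 is controlled by the directing hydroxyl and is translated by the antiperiplanar geometry into the trans ring double bond with C12 cis to C6, while C5 and C8 become trigonal, so either facial isomer of 11 converges on 15, and C1 is untouched. The step needs facial selectivity in the epoxidation, secured by the hydroxyl group and reinforced by the C6–C7 bridge on the other face, and C–C cleavage instead of ether formation, secured because attack of the hydroxyl on the oxirane would need a four-membered or an endo transition state.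

Step 11
Reactants: 15 (1R,9R)-12-hydroxy-13-norcaryophyll-4-en-8-one
Product: 17 (1R,9S)-caryophylla-4,8(13)-dien-12-ol (trans ring double bond; trans-fused cyclobutane), via trans-fused ketone 16 (not isolated)
Conditions: KOtBu, t-BuOH/THF, 25 °C; then Ph3PCH3Br/KOtBu (3 equiv), THF, 25 °C
Reagents that add atoms: methyltriphenylphosphonium bromide C[P+](c1ccccc1)(c1ccccc1)c1ccccc1.[Br-]
Why: Base equilibrates C9 next to the ketone towards the trans-fused bicyclo[7.2.0]undecanone, which is the more stable fusion once the larger ring has nine members and thereby sets C9, and Wittig methylenation then brings in C13 without touching the isolated trans double bond.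

Step 12
Reactants: 17 (1R,9S)-caryophylla-4,8(13)-dien-12-ol
Product: 18 (1R,9S)-caryophylla-4,8(13)-dien-12-al
Conditions: MnO2, CH2Cl2, 25 °C
Reagents that add atoms: none
Why: Manganese dioxide oxidises only the allylic alcohol and works under neutral conditions that preserve the geometry of the strained double bond.

Step 13
Reactants: 18 (1R,9S)-caryophylla-4,8(13)-dien-12-al
Product: 19 (1R,9S)-caryophylla-4,8(13)-dien-12-oic acid (trans ring double bond; carboxyl cis to C6)
Conditions: NaClO2, NaH2PO4, 2-methylbut-2-ene, t-BuOH/H2O, 0 °C
Reagents that add atoms: sodium chlorite [Na+].[O-]Cl=O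
Why: Pinnick oxidation converts the enal into the acid without isomerisation, and the excess of scavenger alkene intercepts hypochlorous acid before it can reach the two double bonds.

Step 14
Reactants: 19 (1R,9S)-caryophylla-4,8(13)-dien-12-oic acid; 20 trans-communic acid
Product: 21 target CNP0330729.1
Conditions: toluene, BHT (1 mol %), 90 °C, sealed tube
Reagents that add atoms: none
Why: Normal-demand Diels–Alder reaction accelerated by the strain of the trans double bond, in which the free terminus C15' bonds to the β-carbon C5 and C12' to C4 (ortho rule for the 1-substituted diene), the diene reaches only the outer face of the trans-cyclononene, the face that peracids attack in caryophyllene, which sets C4 and C5, suprafacial addition keeps C3 and C6 trans, and the carboxyl-endo transition state places C11' cis to the new quaternary carboxyl and so sets C12'.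

Compound list
1 | cyclopent-2-en-1-one | O=C1C=CCC1 | starting material
2 | isobutene | C=C(C)C | starting material
3 | (1R,5R)-6,6-dimethylbicyclo[3.2.0]heptan-2-one | O=C1CC[C@@H]2[C@H]1CC2(C)C | intermediate
4 | (1R,5R)-6,6-dimethyl-2-(trimethylsilyloxy)bicyclo[3.2.0]hept-2-ene | C[Si](C)(C)OC1=CC[C@@H]2[C@H]1CC2(C)C | intermediate
5 | 4-5-4 tricyclic dichlorocyclobutanone | C[Si](C)(C)O[C@]12[C@@H]3CC(C)(C)[C@@H]3C[C@H]1C(=O)C2(Cl)Cl | intermediate
6 | dechlorinated silyloxy cyclobutanone | C[Si](C)(C)O[C@]12[C@@H]3CC(C)(C)[C@@H]3C[C@H]1C(=O)C2 | intermediate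
7 | (1R,7R)-8,8-dimethylbicyclo[5.2.0]nonane-2,4-dione | O=C1CC(=O)CC[C@@H]2[C@H]1CC2(C)C | intermediate
8 | (1R,7R)-4-methoxy-8,8-dimethylbicyclo[5.2.0]non-3-en-2-one | O=C1C=C(OC)CC[C@@H]2[C@H]1CC2(C)C | intermediate
9 | (1R,7R)-2-(tert-butyldimethylsilyloxy)-8,8-dimethylbicyclo[5.2.0]non-2-en-4-one | CC(C)(C)[Si](C)(C)OC1=CC(=O)CC[C@@H]2[C@H]1CC2(C)C | intermediate
10 | ethylene | C=C | starting material
11 | 4-7-4 tricyclic silyloxy ketone | CC(C)(C)[Si](C)(C)O[C@@]12CC[C@@H]1C(=O)CC[C@@H]3[C@H]2CC3(C)C | intermediate
12 | 4-7-4 tricyclic silyl ether with exocyclic methylene | CC(C)(C)[Si](C)(C)O[C@@]12CC[C@@H]1C(=C)CC[C@@H]3[C@H]2CC3(C)C | intermediate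
13 | 4-7-4 tricyclic homoallylic cyclobutanol | O[C@@]12CC[C@@H]1C(=C)CC[C@@H]3[C@H]2CC3(C)C | intermediate
14 | epoxy alcohol (oxirane oxygen cis to the C8 hydroxyl, trans to C6) | O[C@@]12CC[C@@H]1[C@]4(CO4)CC[C@@H]3[C@H]2CC3(C)C | intermediate
15 | (1R,9R)-12-hydroxy-13-norcaryophyll-4-en-8-one | O=C1CC/C=C(CO)/CC[C@@H]2[C@H]1CC2(C)C | intermediate
16 | (1R,9S)-12-hydroxy-13-norcaryophyll-4-en-8-one | O=C1CC/C=C(CO)/CC[C@@H]2[C@@H]1CC2(C)C | intermediate
17 | (1R,9S)-caryophylla-4,8(13)-dien-12-ol | C=C1CC/C=C(CO)/CC[C@@H]2[C@@H]1CC2(C)C | intermediate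
18 | (1R,9S)-caryophylla-4,8(13)-dien-12-al | C=C1CC/C=C(C=O)/CC[C@@H]2[C@@H]1CC2(C)C | intermediate
19 | (1R,9S)-caryophylla-4,8(13)-dien-12-oic acid | C=C1CC/C=C(C(=O)O)/CC[C@@H]2[C@@H]1CC2(C)C | intermediate
20 | trans-communic acid | C=C/C(C)=C/C[C@H]1C(=C)CC[C@@H]2[C@]1(C)CCC[C@]2(C)C(=O)O | starting material
21 | CNP0330729.1 | C=C1CC[C@H]2CC=C(C)[C@@H](C[C@H]3C(=C)CC[C@@H]4[C@]3(C)CCC[C@]4(C)C(=O)O)[C@]2(C(=O)O)CC[C@@H]2[C@@H]1CC2(C)C | target

Total step count: 14. Longest linear sequence: 14 steps (1 to 21; 20 is bought).

Steps most likely to fail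

Step 7. The excited seven-membered enone may relax by twisting about its double bond and then dimerise or decay faster than ethylene traps it.
- The fallback avoids light and sets out from 9.
- The ketone of 9 is methylenated first (Ph3PCH3Br, KOtBu) to the 2-silyloxy-1,3-diene F1.
- Dichloroketene (Cl3CCOCl, Zn/Cu couple) should add thermally to the electron-rich C5=C8 enol ether bond, carbonyl carbon to C5, to give the dichlorocyclobutanone F2.
- Zn and NH4Cl in MeOH remove both chlorines to give the cyclobutanone F3.
- Condensation with TsNHNH2 gives the tosylhydrazone F4.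
- Reduction with catecholborane followed by NaOAc deletes the C6 carbonyl group.
- The sequence comes back to the route at 12.

Step 14. Polymerisation of the diene may compete with a slow cycloaddition, and the endo/exo and facial preferences of the free acid may be weak.
- The fallback sets out from 18, the more electron-poor enal.
- 18 is combined with 20 under high pressure (12 kbar, CH2Cl2, 25 °C), where the more compact endo transition state gains most, to give the aldehyde adduct F7.
- Pinnick oxidation (NaClO2, NaH2PO4, 2-methylbut-2-ene) of its neopentyl aldehyde comes back to the route at 21.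

Step 10. The oxirane may isomerise to an aldehyde under the Lewis acid, or be opened by the neighbouring hydroxyl, before the C5–C8 bond breaks.
- In the fallback a bromonium ion takes the place of the oxirane.
- From 13, N-bromosuccinimide and K2CO3 in CH2Cl2 at −20 °C should attack the same open face.
- The antiperiplanar C5–C8 bond should then break in the same Grob manner to give the keto allylic bromide F5.
- KOAc in DMF gives the keto allylic acetate F6 by SN2 displacement.
- K2CO3 in MeOH brings the sequence back to the route at 15.

Further compounds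
F1 | step 7 | 2-silyloxy-1,3-diene | CC(C)(C)[Si](C)(C)OC1=CC(=C)CC[C@@H]2[C@H]1CC2(C)C
F2 | step 7 | dichlorocyclobutanone | CC(C)(C)[Si](C)(C)O[C@@]12C(Cl)(Cl)C(=O)[C@@H]1C(=C)CC[C@@H]3[C@H]2CC3(C)C
F3 | step 7 | cyclobutanone | CC(C)(C)[Si](C)(C)O[C@@]12CC(=O)[C@@H]1C(=C)CC[C@@H]3[C@H]2CC3(C)C
F4 | step 7 | tosylhydrazone | CC(C)(C)[Si](C)(C)O[C@@]12CC(=NNS(=O)(=O)c4ccc(C)cc4)[C@@H]1C(=C)CC[C@@H]3[C@H]2CC3(C)C
F5 | step 10 | keto allylic bromide | O=C1CC/C=C(CBr)/CC[C@@H]2[C@H]1CC2(C)C
F6 | step 10 | keto allylic acetate | O=C1CC/C=C(COC(C)=O)/CC[C@@H]2[C@H]1CC2(C)C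
F7 | step 14 | aldehyde adduct | C=C1CC[C@H]2CC=C(C)[C@@H](C[C@H]3C(=C)CC[C@@H]4[C@]3(C)CCC[C@]4(C)C(=O)O)[C@]2(C=O)CC[C@@H]2[C@@H]1CC2(C)C
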